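The ten-membered ring is disconnected across its 1,5-diene: C1=C10 and C4=C5 flank the C2–C3 bond, and C5–C10 is the bond of a latent cyclohexane that stores the all-cis C6/C7/C8 triad. One anionic oxy-Cope step on a cis-1-vinyl-2-isopropenylcyclohexanol alkoxide makes C2–C3, breaks C5–C10, fixes both ring-alkene geometries and releases a C1=C10 enolate, trapped as the enol triflate for later methyl coupling. In the precursor carbinol, O6 and O8 are tied together as a p-methoxybenzylidene acetal, which holds the chair with axial O6/O8/O10, equatorial vinyl and axial isopropenyl.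

Key step: step 9

Remarks on the chemistry
- Locants: germacrane numbering is used for the carbocycle at every stage (C5–C10 are the cyclohexane carbons; C6, C7, C8 carry O, isopropyl, O; C10 carries the third oxygen).
- Descriptor correction: the enol triflate is (1(10)E,4E) by the sequence rules, because OTf outranks C9. C9 and C2 are nevertheless cis across C1=C10, and the same geometry becomes 1(10)Z once CH3 replaces OTf.
- Precursor design: two separate ethers on O6 and O8 would leave the cyclohexane free to flip to the chair with equatorial oxygens, which leads to the wrong alkene pair (C9/C2 trans, 4Z). The O6/O8 acetal bridge can exist only with both oxygens axial, so it removes that chair. It also directs the vinyl addition to the exo face and the α-alkenylation to the axial position.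
- Assumption: the (S,S)-lithium amide is taken to remove the axial C5 proton, by analogy with its sense on 4-substituted cyclohexanones; if the sense is opposite, the (R,R)-amide is used and nothing else changes.

Step 1
Reactants: 1 phloroglucinol
Product: 2 2-isopropylphloroglucinol
Conditions: i-PrOH (0.4 equiv), 85% H3PO4, 80 °C; excess 1 recovered
Reagents that add atoms: 2-propanol, CC(C)O
Why: Friedel–Crafts C-alkylation of the very electron-rich triol by the 2-propyl cation should stop at monoalkylation when 1 is in excess, and the three ring positions are equivalent.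

Step 2
Reactants: 2 2-isopropylphloroglucinol
Product: 3 all-cis-2-isopropylcyclohexane-1,3,5-triol
Conditions: H2 (80 bar), 5% Rh/Al2O3, EtOH, 60 °C
Reagents that add atoms: none
Why: heterogeneous arene hydrogenation delivers all hydrogens from the catalyst face, so the three hydroxyls and the isopropyl group should end up cis (C6, C7, C8 relative configuration), and rhodium saturates phenols with little C–O hydrogenolysis.

Step 3
Reactants: 3 all-cis-2-isopropylcyclohexane-1,3,5-triol
Product: 4 all-cis-5-(tert-butyldiphenylsilyloxy)-2-isopropylcyclohexane-1,3-diol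
Conditions: TBDPSCl (1.0 equiv), imidazole, DMF, 0 °C
Reagents that add atoms: tert-butyl(chloro)diphenylsilane, CC(C)(C)[Si](Cl)(c1ccccc1)c1ccccc1
Why: silylation with a bulky chlorosilane should pick the hydroxyl flanked by two CH2 groups (O10) over the two hydroxyls next to the isopropyl-bearing carbon, keeping the meso symmetry.

Step 4
Reactants: 4 all-cis-5-(tert-butyldiphenylsilyloxy)-2-isopropylcyclohexane-1,3-diol
Product: 5 meso O6/O8 p-methoxybenzylidene acetal silyl ether
Conditions: 4-MeOC6H4CH(OMe)2, CSA (cat.), toluene, 50 °C, MeOH removed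
Reagents that add atoms: 4-methoxybenzaldehyde dimethyl acetal, COC(OC)c1ccc(OC)cc1
Why: acid-catalysed transacetalisation of a cis-1,3-diol on cyclohexane can bridge only through the diaxial chair, and thermodynamic control should place the aryl group exo (equatorial on the dioxane) and the acetal hydrogen endo.

Step 5
Reactants: 5 meso O6/O8 p-methoxybenzylidene acetal silyl ether
Product: 6 meso bridged acetal C10 alcohol
Conditions: Bu4NF, THF, rt
Reagents that add atoms: none
Why: fluoride-induced desilylation frees the C10 hydroxyl, and the acetal is inert to these basic conditions.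

Step 6
Reactants: 6 meso bridged acetal C10 alcohol
Product: 7 meso bridged acetal C10 ketone
Conditions: DMP, NaHCO3, CH2Cl2, rt
Reagents that add atoms: none
Why: oxidation of the secondary alcohol with a hypervalent iodine reagent is near-neutral and so should avoid β-elimination of the two acetal oxygens that sit β to the new carbonyl.

Step 7
Reactants: 7 meso bridged acetal C10 ketone; 8 2-bromopropene
Product: 11 C5-isopropenyl ketone, via lithium enolate 9 (not isolated), via chlorozinc enolate 10 (not isolated)
Conditions: (S,S)-[PhCH(Me)]2NLi (from the amine and n-BuLi), LiCl, THF, −100 °C; ZnCl2, −78 °C; 8, Pd(dba)2 (5 mol%), P(t-Bu)3 (10 mol%), −78 °C → rt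
Reagents that add atoms: 2-bromopropene (8), CC(Br)=C
Why: enantiotopos-selective deprotonation of the meso ketone by the chiral lithium amide sets the absolute configuration by enolising toward C5, transmetalation to the less basic zinc enolate should suppress E1cB loss of the β-acetal oxygen and enolate/ketone proton exchange, and palladium-catalysed enolate alkenylation (Negishi-type, through zerovalent palladium) forms the C5–isopropenyl bond on the exo face opposite the acetal bridge, so the new group is axial and trans to O6.

Step 8
Reactants: 11 C5-isopropenyl ketone; 12 vinylmagnesium bromide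
Product: 13 bridged cis-1-vinyl-2-isopropenylcyclohexanol
Conditions: CeCl3, THF, −78 °C; then 12, −78 °C
Reagents that add atoms: vinylmagnesium bromide (12), C=C[Mg]Br
Why: organocerium 1,2-addition avoids enolisation of the epimerisable α-isopropenyl ketone, and because the acetal bridge and the axial O6/O8 cover the endo face the vinyl group should enter on the exo (equatorial) trajectory, giving the C10 alkoxide axial and cis to O6/O8 and the vinyl group cis to the isopropenyl group.

Step 9
Reactants: 13 bridged cis-1-vinyl-2-isopropenylcyclohexanol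
Product: 16 (1(10)E,4E)-cyclodecadienyl C10 enol triflate with O6/O8 acetal, via potassium alkoxide 14 (not isolated), via potassium enolate 15 (not isolated)
Conditions: KH, 18-crown-6, THF, 0 °C → rt; PhNTf2, −78 → 0 °C
Reagents that add atoms: N-phenylbis(trifluoromethanesulfonimide), O=S(=O)(N(c1ccccc1)S(=O)(=O)C(F)(F)F)C(F)(F)F
Why: KH gives alkoxide 14, whose 3-oxido-1,5-diene (C2=C1–C10(O−)–C5–C4=C3) undergoes a [3,3]-sigmatropic shift through a chair six-atom transition state, forming C2–C3 while C5–C10 breaks, as in the known anionic oxy-Cope ring expansions of 1,2-dialkenylcyclohexanols to cyclodeca-1,5-dienolates with O-trapping of the enolate. The ten-membered carbocycle is therefore not closed end to end but arises by four-atom ring expansion of the cyclohexane, with the 1,3-dioxane carried along unchanged. No stereocentre is created: C6, C7 and C8 are spectators and the C5 and C10 centres are erased. The step needs 4E and the C9/C2-cis geometry at C1=C10, and the acetal bridge secures them by holding O6 and O8 diaxial, so that C10–O is axial, vinyl equatorial and isopropenyl axial; on the Cope chair this puts O10 and C6 pseudo-equatorial and C9 pseudo-axial, hence O trans to C2 and C6 trans to C3. The enolate forms only toward C1 and should be sulfonylated on oxygen at −78 °C before proton transfer toward C9, which would allow loss of the C8 oxygen. Strain release in the crowded bicyclic alkoxide should let the shift run at or below room temperature.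

Step 10
Reactants: 16 (1(10)E,4E)-cyclodecadienyl C10 enol triflate with O6/O8 acetal
Product: 17 (1(10)Z,4E)-germacradiene O6/O8 acetal
Conditions: MeMgBr, Fe(acac)3 (5 mol%), THF/NMP, −30 °C
Reagents that add atoms: methylmagnesium bromide, C[Mg]Br
Why: iron-catalysed Kumada-type coupling of an alkenyl triflate with a methyl Grignard reagent proceeds with retention of alkene geometry and should leave the acetal and the C4=C5 alkene untouched.

Step 11
Reactants: 17 (1(10)Z,4E)-germacradiene O6/O8 acetal
Product: 18 C6 PMB ether with free C8 hydroxyl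
Conditions: i-Bu2AlH, CH2Cl2, −78 → 0 °C
Reagents that add atoms: none
Why: reductive opening of a p-methoxybenzylidene acetal by the aluminium hydride breaks the C–O bond of the oxygen it coordinates, expected to be the less encumbered O8 next to the C9 methylene, so the PMB group should stay on the allylic O6 that is shielded by the cis C4 methyl group.

Step 12
Reactants: 18 C6 PMB ether with free C8 hydroxyl; 19 3,4,5-trimethoxybenzoyl chloride
Product: 20 C8 trimethoxybenzoate C6 PMB ether
Conditions: 19, Et3N, DMAP, CH2Cl2, 0 °C → rt
Reagents that add atoms: 3,4,5-trimethoxybenzoyl chloride (19), COc1cc(C(=O)Cl)cc(OC)c1OC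
Why: DMAP-catalysed acylation of the only free hydroxyl installs the C8 ester with retention at C8.

Step 13
Reactants: 20 C8 trimethoxybenzoate C6 PMB ether
Product: 21 C6 allylic alcohol C8 trimethoxybenzoate
Conditions: DDQ, CH2Cl2/pH 7 buffer, 0 °C
Reagents that add atoms: none
Why: oxidative cleavage of the p-methoxybenzyl ether by DDQ is selective for the electron-rich benzylic ether and should spare the aryl ester and both trisubstituted alkenes.

Step 14
Reactants: 21 C6 allylic alcohol C8 trimethoxybenzoate
Product: 22 target 4,5-epoxide
Conditions: VO(acac)2 (5 mol%), t-BuOOH, CH2Cl2, 0 °C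
Reagents that add atoms: tert-butyl hydroperoxide, CC(C)(C)OO
Why: hydroxyl-directed vanadium-catalysed epoxidation delivers oxygen to the C4=C5 face that carries the C6 hydroxyl when C6–H eclipses the alkene (allylic 1,3-strain with the cis C4 methyl), which should give the trans (4S,5S) epoxide, while C1=C10 has no free hydroxyl to direct the reagent and should be left.

Compound list
1 | phloroglucinol (benzene-1,3,5-triol) | Oc1cc(O)cc(O)c1 | starting material
2 | 2-isopropylphloroglucinol | CC(C)c1c(O)cc(O)cc1O | intermediate
3 | all-cis-2-isopropylcyclohexane-1,3,5-triol (meso; three OH and isopropyl on one face) | CC(C)[C@H]1[C@@H](O)C[C@@H](O)C[C@H]1O | intermediate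
4 | all-cis-5-(tert-butyldiphenylsilyloxy)-2-isopropylcyclohexane-1,3-diol (meso; silyl on O10) | CC(C)[C@H]1[C@@H](O)C[C@@H](O[Si](c2ccccc2)(c2ccccc2)C(C)(C)C)C[C@H]1O | intermediate
5 | meso 7-endo-(tert-butyldiphenylsilyloxy)-9-isopropyl-3-exo-(4-methoxyphenyl)-2,4-dioxabicyclo[3.3.1]nonane (O6/O8 acetal; acetal H endo; isopropyl equatorial on the carbocycle) | CC(C)[C@H]1[C@@H]2C[C@@H](O[Si](c3ccccc3)(c3ccccc3)C(C)(C)C)C[C@H]1O[C@H](c1ccc(OC)cc1)O2 | intermediate
6 | meso 9-isopropyl-3-exo-(4-methoxyphenyl)-2,4-dioxabicyclo[3.3.1]nonan-7-endo-ol | CC(C)[C@H]1[C@@H]2C[C@@H](O)C[C@H]1O[C@H](c1ccc(OC)cc1)O2 | intermediate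
7 | meso 9-isopropyl-3-exo-(4-methoxyphenyl)-2,4-dioxabicyclo[3.3.1]nonan-7-one (C10 ketone) | CC(C)[C@H]1[C@@H]2CC(=O)C[C@H]1O[C@H](c1ccc(OC)cc1)O2 | intermediate
8 | 2-bromopropene | CC(Br)=C | starting material
9 | lithium enolate of 7 toward C5 (C5=C10; single enantiomer) | CC(C)[C@H]1[C@@H]2C=C(O[Li])C[C@H]1O[C@H](c1ccc(OC)cc1)O2 | intermediate
10 | chlorozinc enolate (C5=C10) | CC(C)[C@H]1[C@@H]2C=C(O[Zn]Cl)C[C@H]1O[C@H](c1ccc(OC)cc1)O2 | intermediate
11 | 6-isopropenyl-9-isopropyl-3-exo-(4-methoxyphenyl)-2,4-dioxabicyclo[3.3.1]nonan-7-one (C5 isopropenyl axial on the carbocycle, trans to O6) | CC(C)[C@H]1[C@@H]2[C@H](C(C)=C)C(=O)C[C@H]1O[C@H](c1ccc(OC)cc1)O2 | intermediate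
12 | vinylmagnesium bromide | C=C[Mg]Br | starting material
13 | 6-isopropenyl-9-isopropyl-3-exo-(4-methoxyphenyl)-7-vinyl-2,4-dioxabicyclo[3.3.1]nonan-7-ol (C10–OH axial, endo, cis to O6 and O8; vinyl equatorial, cis to the axial C5 isopropenyl; isopropenyl trans to O6) | O[C@@]1(C=C)C[C@H]2O[C@H](c3ccc(OC)cc3)O[C@H]([C@@H]2C(C)C)[C@@H]1C(C)=C | intermediate
14 | potassium alkoxide of 13 | [K]O[C@@]1(C=C)C[C@H]2O[C@H](c3ccc(OC)cc3)O[C@H]([C@@H]2C(C)C)[C@@H]1C(C)=C | intermediate
15 | potassium C1=C10 enolate of the ring-expanded 4E-cyclodecadienone (O trans to C2; O6/O8 acetal) | COc1ccc(cc1)[C@H]1O[C@@H]2C/C(O[K])=C\CC/C(C)=C/[C@H](O1)[C@@H]2C(C)C | intermediate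
16 | (1(10)E,4E)-7-isopropyl-4-methyl-6,8-O-(4-methoxybenzylidene)-10-(trifluoromethylsulfonyloxy)cyclodeca-1(10),4-diene-6,8-diol (C9 and C2 cis across C1=C10; O6, isopropyl, O8 all cis) | COc1ccc(cc1)[C@H]1O[C@@H]2C/C(OS(=O)(=O)C(F)(F)F)=C\CC/C(C)=C/[C@H](O1)[C@@H]2C(C)C | intermediate
17 | (1(10)Z,4E)-6,8-O-(4-methoxybenzylidene)germacra-1(10),4-diene-6,8-diol (C6, C7, C8 as in the target) | COc1ccc(cc1)[C@H]1O[C@@H]2C/C(C)=C\CC/C(C)=C/[C@H](O1)[C@@H]2C(C)C | intermediate
18 | (1(10)Z,4E)-6-(4-methoxybenzyloxy)germacra-1(10),4-dien-8-ol | O[C@@H]1C/C(C)=C\CC/C(C)=C/[C@H](OCc2ccc(OC)cc2)[C@@H]1C(C)C | intermediate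
19 | 3,4,5-trimethoxybenzoyl chloride | COc1cc(C(=O)Cl)cc(OC)c1OC | starting material
20 | (1(10)Z,4E)-6-(4-methoxybenzyloxy)germacra-1(10),4-dien-8-yl 3,4,5-trimethoxybenzoate | COc1cc(C(=O)O[C@@H]2C/C(C)=C\CC/C(C)=C/[C@H](OCc3ccc(OC)cc3)[C@@H]2C(C)C)cc(OC)c1OC | intermediate
21 | (1(10)Z,4E)-6-hydroxygermacra-1(10),4-dien-8-yl 3,4,5-trimethoxybenzoate | COc1cc(C(=O)O[C@@H]2C/C(C)=C\CC/C(C)=C/[C@H](O)[C@@H]2C(C)C)cc(OC)c1OC | intermediate
22 | (1(10)Z,4S,5S,6R,7S,8R)-4,5-epoxy-6-hydroxygermacr-1(10)-en-8-yl 3,4,5-trimethoxybenzoate (CNP0260213.11) | COc1cc(C(=O)O[C@@H]2C/C(C)=C\CC[C@]3(C)O[C@H]3[C@H](O)[C@@H]2C(C)C)cc(OC)c1OC | target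

Total step count: 14. Longest linear sequence: 14 steps (1 → 22); compounds 8, 12 and 19 are purchased.

Steps most likely to fail

Step 9. The rearrangement may pass through a boat-type array, or through a boat form of the carbocycle, which would invert one alkene geometry. The potassium enolate may also exchange protons toward C9 before O-sulfonylation is complete, which opens the way to loss of the C8 oxygen. The fallback sets out from 13: alkoxide 14 is rearranged as before and enolate 15 is trapped at −78 °C with ClP(O)(OEt)2, which phosphorylates potassium enolates quickly, to give the enol diethyl phosphate F2. F2 is robust enough to isolate, so its geometry can be checked. A Kumada coupling with MeMgBr and Ni(acac)2 then installs the C10 methyl with retention, and the route is rejoined at 17.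

Step 7. The C5 enolate may expel the β-acetal oxygen (E1cB). A slow coupling may allow enolate/ketone proton exchange that erodes enantiomeric purity, and the axial isopropenyl group may epimerise or move into conjugation. The fallback sets out from 7: enolates 9 and 10 are made as before but without palladium, and acetone is added at −78 °C so that the zinc aldolate forms on the exo face. Cold quench gives the 2-hydroxypropan-2-yl ketone F1. Dehydration with SOCl2/pyridine at −20 °C, a kinetic elimination toward a methyl hydrogen of the tertiary chlorosulfite, then gives the isopropenyl group, and the route is rejoined at 11.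

Step 11. The hydride may open the acetal in the opposite sense and leave the PMB group on O8, because the two acetal oxygens are both secondary and differ only in their flanking carbons. The fallback sets out from 17 and does not rely on that opening. Transacetalisation with PPTS in MeOH removes the bridge to give the 6,8-diol F3. VO(acac)2/t-BuOOH then epoxidises only C4=C5, which the allylic C6 hydroxyl directs far faster than the homoallylic C8 hydroxyl can direct C1=C10, giving the epoxy diol F4. One equivalent of 19 with Et3N/DMAP at −20 °C should acylate the C8 hydroxyl, since the C6 hydroxyl is deactivated by the adjacent epoxide and sits between two branched carbons. The route is rejoined at 22.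

Further compounds
F1 | step 7 | 6-(2-hydroxypropan-2-yl)-9-isopropyl-3-exo-(4-methoxyphenyl)-2,4-dioxabicyclo[3.3.1]nonan-7-one (side chain axial on C5, trans to O6) | CC(C)[C@H]1[C@@H]2[C@H](C(C)(C)O)C(=O)C[C@H]1O[C@H](c1ccc(OC)cc1)O2
F2 | step 9 | (1(10)E,4E)-enol diethyl phosphate of the ring-expanded dienone (O6/O8 acetal; C9 and C2 cis) | COc1ccc(cc1)[C@H]1O[C@@H]2C/C(OP(=O)(OCC)OCC)=C\CC/C(C)=C/[C@H](O1)[C@@H]2C(C)C
F3 | step 11 | (1(10)Z,4E)-germacra-1(10),4-diene-6,8-diol (C6, C7, C8 as in the target) | O[C@@H]1C/C(C)=C\CC/C(C)=C/[C@H](O)[C@@H]1C(C)C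
F4 | step 11 | (1(10)Z,4S,5S,6R,7R,8R)-4,5-epoxygermacr-1(10)-ene-6,8-diol | O[C@@H]1C/C(C)=C\CC[C@]2(C)O[C@H]2[C@H](O)[C@@H]1C(C)C
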